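## Analysis of the target

Ficucaricone C (20) is a 2,2-dimethyl-2H-chromene whose benzene ring (ring A) is a fully differentiated phloroglucinol. Chromene numbering is used for ring A throughout, also for the open precursors: O1 sits on C8a, C5 carries the methoxy group, C7 the free hydroxyl, C8 the only ring hydrogen, and C6 the 1,2-diketone C1'–C2' that ends in the 4-prenyloxyphenyl ring B. There is no stereocentre, so the problem is purely regiochemical: three oxygens of a symmetric triol must become pyran ether, methyl ether and free phenol, and the pyran must be fused at C4a, not at C8. The sensitive groups are the aryl prenyl ether of ring B (ionises in strong acid, undergoes its own Claisen shift near 200 °C), the C3=C4 double bond (acid, electrophiles, oxidants) and the 1,2-diketone (benzilic acid rearrangement with hydroxide, condensation with amines and enolates). The difficulty is that C4a and C8 are electronically almost alike, each lying between two oxygens. The route rests on the fact that C4a lies between the C5 and C8a oxygens while the C1' carbonyl on C6 can close a six-membered hydrogen-bonded chelate with a free hydroxyl on C5. With the C7 oxygen masked, this chelate makes the C8a–C4a bond different from the C8a–C8 bond and can direct C–C bond formation to C4a; the same hydroxyl is then methylated and the masked one released.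

## Retrosynthetic reasoning

**20 ⇒ 19 ⇒ 18 (two ether O–C bonds).** The acetal O–CH2 bond on the C7 oxygen of 19 is cut first, then the O–CH3 bond on C5. The order follows from the plan: the C5 hydroxyl of 18 must stay free until the pyran is in place, and the C7 oxygen must stay masked while C5–OH is methylated. A MOM acetal ortho to a ketone leaves under acid mild enough for the prenyl ether and the chromene. Forward, a hindered chelated phenol has to be methylated and one acetal cleaved.

**18 ⇒ 14 (C4–C4a and O1–C2).** Opening the pyran of 18 at O1–C2 gives the vinyl ortho-quinone methide 17. A reverse 1,5-hydrogen shift leads to allenyl phenol 16 and its keto tautomer 15. A reverse [3,3] shift cuts C4–C4a and returns the five-carbon unit to the C8a oxygen as the 1,1-dimethylpropargyl ether 14. This cut replaces a C–C bond formation between two oxygens by an O-alkylation of the most acidic phenol plus a neutral thermal isomerisation, and in 14 the hydrogen bond between C5–OH and C1'=O can tell C4a from C8. One ring and one skeletal bond are gained without reagents. Forward, the shift must go to C4a, the ring must close through the C8a oxygen, and the ring B prenyl ether must stay untouched.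

**14 ⇒ 13 ⇒ 11 ⇒ 10 (O-alkyl bonds).** Cutting the acetal on the C7 oxygen of 14 gives 13, whose C5 and C7 hydroxyls are equivalent by symmetry, so mono-protection needs no regiocontrol and leaves the other hydroxyl as the steering group. Cutting the propargylic O–C bond of 13 gives triol 11, whose C8a hydroxyl is para to the carbonyl, the most acidic and the only one not flanked by the acyl group. Triol 11 goes back to its tris-MOM ether 10 because the C–C bond formations need a ring A without acidic protons.

**10 ⇒ 8 + 9 and 8 ⇒ 7 + 6 (C2'–ring B carbon and C6–C1').** Both carbonyl carbons come from the oxalic diamide 6, a two-carbon dielectrophile that stops at the ketone level at each end. The ring A bond is made first: the ketone of 8 is then screened by two ortho MOM ethers, so 9 can distinguish it from the remaining amide. The opposite order would leave an unhindered ring B ketone next to the amide. On 2 all three ring hydrogens are equivalent, so the acylation raises no regiochemical question.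

**9 ⇒ 5 ⇒ 3 + 4 and 7 ⇒ 2 ⇒ 1.** The two organometallic partners come from an aryl bromide by metal insertion and from an arene by directed metalation. 5 is the O-prenyl ether of 3, and 2 is the tris-MOM ether of 1. The route therefore starts from 1, 3, 4, 6 and the propargylic chloride 12.

## Alternatives that were turned down

**Alternative 1: aryne insertion into a masked glyoxylic acid.**
- Disconnection: the C6–C1' and C7–O bonds are removed together.
- Forward key step: fluoride unmasks aryne A3 from silyl triflate A2. The carboxylate oxygen of the ketal-protected acid A4 adds at C7, remote from the methoxy group. The negative charge developing at C6, next to the methoxy group, takes over the acyl group and gives A1, which needs only ketal hydrolysis.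
- For it: acyl group and free C7 hydroxyl arrive in one operation with methoxy-controlled regiochemistry, and A1 is one deprotection from 20. In convergence and in steps after fragment union it is stronger than the chosen route.
- Against it: A2 already needs a regiodefined chromene carrying adjacent silyl and triflate groups beside the methoxy group, so the pyran regiochemistry is not solved but moved. The acyl transfer must pass through a strained four-membered arrangement onto a carbonyl beside a quaternary ketal carbon, and protonation before transfer would stop at O-arylation. The aryne can also engage the chromene and prenyl alkenes.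
- Comparison: the chosen route offers classical steps from a symmetric arene and a single selectivity question with a clear structural handle.

**Alternative 2: isocyanide carbon as acyl anion linchpin.**
- Disconnection: the ring B carbon–C2' and C2'–C1' bonds, with C2' delivered by an isocyanide.
- Forward key step: aryllithium A8 (from 5 by bromine–lithium exchange) adds to the isocyanide carbon of A7 to give lithium aldimine A9. A9 adds to aldehyde A6, and aqueous acid hydrolyses the C=N bond to the racemic benzoin A5.
- For it: both halves are complete before union, and the benzoin stereocentre is irrelevant because it is oxidised away. In convergence it is at least equal to the chosen route.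
- Against it: A5 is at the wrong oxidation level, so an oxidation in the presence of the chromene and prenyl alkenes and a deprotection follow. The aldehyde of A6 is flanked by two ortho ethers. The regiochemistry of the chromene in A6 still has to be set separately.
- Comparison: the chosen route carries the diketone at the right oxidation level from step 4 and uses it as the control element for the pyran.

**Alternative 3: oxalyl bis-amide linchpin on a preformed chromene.**
- Disconnection: C6–C1' and C2'–ring B carbon, late in the synthesis.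
- Forward key step: A11 is metalated at C6 by bromine–lithium exchange and added to 6, then 9 is added, and work-up releases A10, which is identical with 19.
- For it: the most convergent plan, with the same dependable linchpin chemistry as steps 3 and 4. No thermal step in the presence of the prenyl ether and no methylation of a chelated phenol are needed. In convergence and steps after union it is stronger.
- Against it: A11 needs the pyran fused with defined regiochemistry and a bromine at C6 between two ethers. Without an acyl group at C6 there is no chelate to steer the annulation, and electrophilic bromination would prefer the less hindered C8 or the C3=C4 bond.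
- Comparison: the chosen route puts the acyl group on the symmetric arene first, where no regiochemistry arises, and then lets it direct the annulation.

Key step: step 8

Remark on the chemistry: the ortho-hydroxy benzils 11, 13, 14, 18 and 20 are written as open, hydrogen-bonded diketones; reversible ring–chain tautomerism to cyclic hemiketals is assumed not to divert material.

## Route

Step 1
Reactants: 1 phloroglucinol (benzene-1,3,5-triol)
Product: 2 1,3,5-tris(methoxymethoxy)benzene
Conditions: NaH, MOMCl, DMF, 0 °C to rt
Reagents that add atoms: chloromethyl methyl ether (MOMCl), COCCl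
Why: Threefold Williamson-type O-alkylation of the phenoxide with the hard chloromethyl ether, which strongly prefers oxygen over carbon; the product is the symmetric arene in which all three ring C–H bonds are equivalent.

Step 2
Reactants: 3 4-bromophenol, 4 prenyl bromide (1-bromo-3-methylbut-2-ene)
Product: 5 1-bromo-4-(3-methylbut-2-enyloxy)benzene
Conditions: K2CO3, acetone, reflux
Reagents that add atoms: none
Why: Williamson ether synthesis; the phenoxide displaces bromide at the primary allylic carbon, and carbonate in acetone is too mild for C-alkylation or a Claisen shift.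

Step 3
Reactants: 2 1,3,5-tris(methoxymethoxy)benzene, 6 N,N'-dimethoxy-N,N'-dimethyloxamide
Product: 8 N-methoxy-N-methyl-2-oxo-2-[2,4,6-tris(methoxymethoxy)phenyl]acetamide, via aryllithium 7 (not isolated)
Conditions: n-BuLi, THF, 0 °C; then 6 (1.5 equiv, inverse addition), THF, −78 °C; aq. NH4Cl
Reagents that add atoms: none
Why: Directed ortho-metalation between two MOM ethers (every ring C–H is equivalent) followed by acylation of 7 with one amide group of 6 (Weinreb ketone synthesis). The N-methoxy-N-methyl amide takes up one aryl group only, and inverse addition to an excess of 6 keeps the second amide group intact.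

Step 4
Reactants: 5 1-bromo-4-(3-methylbut-2-enyloxy)benzene, 8 N-methoxy-N-methyl-2-oxo-2-[2,4,6-tris(methoxymethoxy)phenyl]acetamide
Product: 10 1-[4-(3-methylbut-2-enyloxy)phenyl]-2-[2,4,6-tris(methoxymethoxy)phenyl]ethane-1,2-dione, via Grignard reagent 9 (not isolated)
Conditions: Mg, I2 (cat.), THF, 45 °C; then 8, THF, −78 to 0 °C; aq. NH4Cl
Reagents that add atoms: none
Why: Magnesium insertion gives 9, which adds to the amide carbonyl of 8 (Weinreb ketone synthesis) and releases the second ketone on work-up. The ketone of 8 is flanked by two ortho MOM ethers and deactivated by the trioxygenated ring, so it should be spared; the aryl prenyl ether is inert to Mg and to the Grignard reagent.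

Step 5
Reactants: 10 1-[4-(3-methylbut-2-enyloxy)phenyl]-2-[2,4,6-tris(methoxymethoxy)phenyl]ethane-1,2-dione
Product: 11 1-[4-(3-methylbut-2-enyloxy)phenyl]-2-(2,4,6-trihydroxyphenyl)ethane-1,2-dione
Conditions: 2 M aq. HCl, MeOH, 40 °C
Reagents that add atoms: none
Why: Acid-catalysed acetal exchange with methanol removes all three MOM groups as dimethoxymethane, the two ortho ones with help from the neighbouring carbonyl. Dilute acid at 40 °C should stay below the threshold for ionisation of the aryl prenyl ether, and the diketone forms hemiketals only reversibly.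

Step 6
Reactants: 11 1-[4-(3-methylbut-2-enyloxy)phenyl]-2-(2,4,6-trihydroxyphenyl)ethane-1,2-dione, 12 3-chloro-3-methylbut-1-yne
Product: 13 1-[2,6-dihydroxy-4-(2-methylbut-3-yn-2-yloxy)phenyl]-2-[4-(3-methylbut-2-enyloxy)phenyl]ethane-1,2-dione
Conditions: K2CO3 (1.1 equiv), KI, CuI (cat.), MeCN, 45 °C, Ar
Reagents that add atoms: none
Why: Williamson-type O-alkylation of a phenoxide with a tertiary propargylic chloride under CuI catalysis. With about one equivalent of base only the C8a hydroxyl, para to the carbonyl and the most acidic, is ionised, while the two flanking hydroxyls are hindered and share the hydrogen bond to C1'=O, the bias that generally allows 4-O-monoalkylation of 2,4,6-trihydroxyaryl ketones. At 45 °C the Claisen shift does not yet start.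

Step 7
Reactants: 13 1-[2,6-dihydroxy-4-(2-methylbut-3-yn-2-yloxy)phenyl]-2-[4-(3-methylbut-2-enyloxy)phenyl]ethane-1,2-dione
Product: 14 1-[2-hydroxy-6-(methoxymethoxy)-4-(2-methylbut-3-yn-2-yloxy)phenyl]-2-[4-(3-methylbut-2-enyloxy)phenyl]ethane-1,2-dione
Conditions: MOMCl (1.1 equiv), K2CO3, MeCN, 0 °C to rt
Reagents that add atoms: chloromethyl methyl ether (MOMCl), COCCl
Why: The two hydroxyls of 13 are equivalent by symmetry, so the first Williamson-type O-alkylation has no regiochemical choice. The hydroxyl that remains is locked in the hydrogen bond to C1'=O and is much less nucleophilic, which should stop the reaction at the mono-MOM ether.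

Step 8
Reactants: 14 1-[2-hydroxy-6-(methoxymethoxy)-4-(2-methylbut-3-yn-2-yloxy)phenyl]-2-[4-(3-methylbut-2-enyloxy)phenyl]ethane-1,2-dione
Product: 18 1-[5-hydroxy-7-(methoxymethoxy)-2,2-dimethyl-2H-chromen-6-yl]-2-[4-(3-methylbut-2-enyloxy)phenyl]ethane-1,2-dione, via allenyl dienone 15 (not isolated), via allenyl phenol 16 (not isolated), via vinyl ortho-quinone methide 17 (not isolated)
Conditions: o-xylene (degassed), 135 °C
Reagents that add atoms: none
Why: This is the aromatic propargyl Claisen cascade, the established thermal route from aryl 1,1-dimethylpropargyl ethers to 2,2-dimethyl-2H-chromenes. A [3,3] shift moves the propargyl unit from the C8a oxygen to C4a as an allene (15, new C4–C4a bond), enolisation gives 16, a 1,5-hydrogen shift from the C8a hydroxyl to the central allene carbon gives the Z quinone methide 17, and a thermally allowed disrotatory oxa-6π electrocyclisation re-forms O1–C2 and closes the six-membered pyran with rearomatisation. No stereocentre results, since C2 carries two methyl groups and the sp3 carbon of 15 is lost on enolisation. The step needs regioselectivity between C4a and C8, both of which lie between two oxygens. The resonance-assisted hydrogen bond C5–OH···O=C1' favours the Kekulé structure with C5=C6, C7=C8 and C8a=C4a double bonds, so the O–C8a=C4a unit used by the shift has the higher π-bond order, and 15 keeps the chelated enol–ketone unit whereas its C8 isomer would give it up; the MOM ether on the C7 oxygen offers no such hydrogen bond. Closure through the C8a oxygen and not the C5 oxygen follows because the C8a oxygen is the carbonyl of 15 and the C5 hydroxyl proton stays locked in the chelate. The ring B prenyl ether, para to a carbonyl, needs roughly 200 °C for its own [3,3] shift, so 135 °C secures chemoselectivity, and the MOM ether, the diketone and the prenyl alkene are inert under neutral thermal conditions.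

Step 9
Reactants: 18 1-[5-hydroxy-7-(methoxymethoxy)-2,2-dimethyl-2H-chromen-6-yl]-2-[4-(3-methylbut-2-enyloxy)phenyl]ethane-1,2-dione
Product: 19 1-[5-methoxy-7-(methoxymethoxy)-2,2-dimethyl-2H-chromen-6-yl]-2-[4-(3-methylbut-2-enyloxy)phenyl]ethane-1,2-dione
Conditions: MeI, K2CO3, DMF, 40 °C
Reagents that add atoms: iodomethane, CI
Why: Williamson O-methylation; the only acidic site is the chelated C5 hydroxyl, whose phenoxide forms with K2CO3 in DMF and is methylated by the small electrophile despite its two neighbours. There is no enolisable C–H, and anhydrous carbonate does not trigger the benzilic acid rearrangement.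

Step 10
Reactants: 19 1-[5-methoxy-7-(methoxymethoxy)-2,2-dimethyl-2H-chromen-6-yl]-2-[4-(3-methylbut-2-enyloxy)phenyl]ethane-1,2-dione
Product: 20 ficucaricone C, 1-(7-hydroxy-5-methoxy-2,2-dimethyl-2H-chromen-6-yl)-2-[4-(3-methylbut-2-enyloxy)phenyl]ethane-1,2-dione
Conditions: 1 M aq. HCl, MeOH, 35 °C
Reagents that add atoms: none
Why: Acid-catalysed cleavage of the MOM acetal, accelerated by the ortho carbonyl, which then holds the liberated C7 hydroxyl in a hydrogen bond. The conditions are milder than in step 5, so the prenyl ether and the chromene double bond should survive.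

## Compound list

1 | phloroglucinol (benzene-1,3,5-triol) | Oc1cc(O)cc(O)c1 | starting material
2 | 1,3,5-tris(methoxymethoxy)benzene | COCOc1cc(OCOC)cc(OCOC)c1 | intermediate
3 | 4-bromophenol | Oc1ccc(Br)cc1 | starting material
4 | prenyl bromide (1-bromo-3-methylbut-2-ene) | CC(C)=CCBr | starting material
5 | 1-bromo-4-(3-methylbut-2-enyloxy)benzene | CC(C)=CCOc1ccc(Br)cc1 | intermediate
6 | N,N'-dimethoxy-N,N'-dimethyloxamide | CON(C)C(=O)C(=O)N(C)OC | starting material
7 | [2,4,6-tris(methoxymethoxy)phenyl]lithium (not isolated) | [Li]c1c(OCOC)cc(OCOC)cc1OCOC | intermediate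
8 | N-methoxy-N-methyl-2-oxo-2-[2,4,6-tris(methoxymethoxy)phenyl]acetamide | CON(C)C(=O)C(=O)c1c(OCOC)cc(OCOC)cc1OCOC | intermediate
9 | [4-(3-methylbut-2-enyloxy)phenyl]magnesium bromide (not isolated) | CC(C)=CCOc1ccc([Mg]Br)cc1 | intermediate
10 | 1-[4-(3-methylbut-2-enyloxy)phenyl]-2-[2,4,6-tris(methoxymethoxy)phenyl]ethane-1,2-dione | COCOc1cc(OCOC)c(C(=O)C(=O)c2ccc(OCC=C(C)C)cc2)c(OCOC)c1 | intermediate
11 | 1-[4-(3-methylbut-2-enyloxy)phenyl]-2-(2,4,6-trihydroxyphenyl)ethane-1,2-dione | Oc1cc(O)c(C(=O)C(=O)c2ccc(OCC=C(C)C)cc2)c(O)c1 | intermediate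
12 | 3-chloro-3-methylbut-1-yne | C#CC(C)(C)Cl | starting material
13 | 1-[2,6-dihydroxy-4-(2-methylbut-3-yn-2-yloxy)phenyl]-2-[4-(3-methylbut-2-enyloxy)phenyl]ethane-1,2-dione | C#CC(C)(C)Oc1cc(O)c(C(=O)C(=O)c2ccc(OCC=C(C)C)cc2)c(O)c1 | intermediate
14 | 1-[2-hydroxy-6-(methoxymethoxy)-4-(2-methylbut-3-yn-2-yloxy)phenyl]-2-[4-(3-methylbut-2-enyloxy)phenyl]ethane-1,2-dione | C#CC(C)(C)Oc1cc(O)c(C(=O)C(=O)c2ccc(OCC=C(C)C)cc2)c(OCOC)c1 | intermediate
15 | 1-[2-hydroxy-6-(methoxymethoxy)-3-(3-methylbuta-1,2-dienyl)-4-oxocyclohexa-1,5-dienyl]-2-[4-(3-methylbut-2-enyloxy)phenyl]ethane-1,2-dione (racemic, not isolated) | O=C1C=C(OCOC)C(C(=O)C(=O)c2ccc(OCC=C(C)C)cc2)=C(O)C1C=C=C(C)C | intermediate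
16 | 1-[2,4-dihydroxy-6-(methoxymethoxy)-3-(3-methylbuta-1,2-dienyl)phenyl]-2-[4-(3-methylbut-2-enyloxy)phenyl]ethane-1,2-dione (not isolated) | CC(C)=C=Cc1c(O)cc(OCOC)c(C(=O)C(=O)c2ccc(OCC=C(C)C)cc2)c1O | intermediate
17 | 1-[(3Z)-2-hydroxy-6-(methoxymethoxy)-3-(3-methylbut-2-enylidene)-4-oxocyclohexa-1,5-dienyl]-2-[4-(3-methylbut-2-enyloxy)phenyl]ethane-1,2-dione (not isolated) | CC(C)=C/C=C1\C(=O)C=C(OCOC)C(C(=O)C(=O)c2ccc(OCC=C(C)C)cc2)=C1O | intermediate
18 | 1-[5-hydroxy-7-(methoxymethoxy)-2,2-dimethyl-2H-chromen-6-yl]-2-[4-(3-methylbut-2-enyloxy)phenyl]ethane-1,2-dione | COCOc1cc2OC(C)(C)C=Cc2c(O)c1C(=O)C(=O)c1ccc(OCC=C(C)C)cc1 | intermediate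
19 | 1-[5-methoxy-7-(methoxymethoxy)-2,2-dimethyl-2H-chromen-6-yl]-2-[4-(3-methylbut-2-enyloxy)phenyl]ethane-1,2-dione | COCOc1cc2OC(C)(C)C=Cc2c(OC)c1C(=O)C(=O)c1ccc(OCC=C(C)C)cc1 | intermediate
20 | ficucaricone C, 1-(7-hydroxy-5-methoxy-2,2-dimethyl-2H-chromen-6-yl)-2-[4-(3-methylbut-2-enyloxy)phenyl]ethane-1,2-dione | COc1c2c(cc(O)c1C(=O)C(=O)c1ccc(OCC=C(C)C)cc1)OC(C)(C)C=C2 | target

## Step count and uncertain steps

Total: 10 steps. Longest linear sequence: 9 steps (steps 1 and 3 to 10, from 1); step 2 is the side branch.

**Step 8 (key step).** The most likely failure is poor regiocontrol of the [3,3] shift, with migration to C8 instead of C4a, because both carbons lie between two oxygens and the bias rests on the hydrogen bond alone. Closure through the C5 oxygen or a slow Claisen shift of the ring B prenyl ether on long heating are lesser risks. The fallback sets out from 13 and rejoins at 18. Heating symmetric 13 in o-xylene at 135 °C should run the same cascade, but C4a and C8 are now equivalent, so only 1-(5,7-dihydroxy-2,2-dimethyl-2H-chromen-6-yl)-2-[4-(3-methylbut-2-enyloxy)phenyl]ethane-1,2-dione F1 can form. The regiochemical decision is thereby moved to an O-alkylation. With one equivalent of MOMCl and K2CO3 the C7 hydroxyl, next to C8–H, should react in preference to the C5 hydroxyl, which is buttressed by the peri C4–H and held in the chelate, to give 18. An isomeric MOM ether would be separated and returned to F1 with dilute acid.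

**Step 6.** The likely failures are over-alkylation at a flanking hydroxyl, C-alkylation of the electron-rich ring, or slow substitution at the tertiary chloride with decay of the triol. The fallback sets out from 1 and rejoins at 14; it differentiates the C8a oxygen before acylation so that the propargylation meets a single free phenol.
- Partial protection of 1 (NaH and MOMCl, two equivalents each) gives 3,5-bis(methoxymethoxy)phenol F2, with 2 as a usable co-product.
- TIPSCl and imidazole give [3,5-bis(methoxymethoxy)phenoxy]tri(propan-2-yl)silane F3.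
- Lithiation between the two MOM ethers and acylation with 6 as in step 3 give 2-[2,6-bis(methoxymethoxy)-4-tri(propan-2-yl)silyloxyphenyl]-N-methoxy-N-methyl-2-oxoacetamide F4.
- Addition of 9 as in step 4 gives 1-[2,6-bis(methoxymethoxy)-4-tri(propan-2-yl)silyloxyphenyl]-2-[4-(3-methylbut-2-enyloxy)phenyl]ethane-1,2-dione F5.
- TBAF in THF at 0 °C frees 1-[4-hydroxy-2,6-bis(methoxymethoxy)phenyl]-2-[4-(3-methylbut-2-enyloxy)phenyl]ethane-1,2-dione F6.
- 12 with K2CO3 and CuI gives 1-[2,6-bis(methoxymethoxy)-4-(2-methylbut-3-yn-2-yloxy)phenyl]-2-[4-(3-methylbut-2-enyloxy)phenyl]ethane-1,2-dione F7.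
- Dilute HCl in MeOH at rt removes one of the two equivalent ortho MOM groups with carbonyl assistance and should stop there, because the freed hydroxyl ties up the carbonyl, giving 14.

**Step 5.** The likely failure is loss of the ring B prenyl group by acid-promoted ionisation of the allylic ether while the slower para acetal is still being cleaved. The fallback sets out from 8 and rejoins at 19; ring B enters only after the acid step and the thermal step.
- HCl in MeOH converts 8 into N-methoxy-N-methyl-2-oxo-2-(2,4,6-trihydroxyphenyl)acetamide F8.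
- 12 with K2CO3 and CuI gives 2-[2,6-dihydroxy-4-(2-methylbut-3-yn-2-yloxy)phenyl]-N-methoxy-N-methyl-2-oxoacetamide F9.
- MOMCl and K2CO3 give 2-[2-hydroxy-6-(methoxymethoxy)-4-(2-methylbut-3-yn-2-yloxy)phenyl]-N-methoxy-N-methyl-2-oxoacetamide F10.
- Heating in o-xylene at 135 °C, steered by the same C5–OH···O=C1' chelate, gives 2-[5-hydroxy-7-(methoxymethoxy)-2,2-dimethyl-2H-chromen-6-yl]-N-methoxy-N-methyl-2-oxoacetamide F11.
- MeI and K2CO3 give N-methoxy-2-[5-methoxy-7-(methoxymethoxy)-2,2-dimethyl-2H-chromen-6-yl]-N-methyl-2-oxoacetamide F12.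
- Addition of 9 to the amide of F12, whose ketone is screened by two ortho ethers, gives 19.

**Step 4.** The likely failure is addition of the Grignard reagent to the ketone carbonyl of 8 in competition with the amide carbonyl. The fallback sets out from 5 and 2 (through 9 and 7) and rejoins at 10; neither ketone is free while a nucleophile is present. 9 is added to 1,4-dimethylpiperazine-2,3-dione (CN1CCN(C)C(=O)C1=O) in THF to give bromomagnesium 1,4-dimethyl-2-[4-(3-methylbut-2-enyloxy)phenyl]-3-oxopiperazin-2-olate F13, in which the first carbonyl is stored as a hemiaminal alkoxide. In the same flask 7 adds to the remaining amide to give the mixed lithium bromomagnesium 1,4-dimethyl-2-[4-(3-methylbut-2-enyloxy)phenyl]-3-[2,4,6-tris(methoxymethoxy)phenyl]piperazine-2,3-diolate F14. Brief treatment with cold dilute aqueous acid releases both carbonyl groups and gives 10. The price is a more hindered second addition than in step 4.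

## Further compounds

F1 | step 8 | 1-(5,7-dihydroxy-2,2-dimethyl-2H-chromen-6-yl)-2-[4-(3-methylbut-2-enyloxy)phenyl]ethane-1,2-dione | CC1(C)C=Cc2c(O)c(C(=O)C(=O)c3ccc(OCC=C(C)C)cc3)c(O)cc2O1
F2 | step 6 | 3,5-bis(methoxymethoxy)phenol | COCOc1cc(O)cc(OCOC)c1
F3 | step 6 | [3,5-bis(methoxymethoxy)phenoxy]tri(propan-2-yl)silane | COCOc1cc(OCOC)cc(O[Si](C(C)C)(C(C)C)C(C)C)c1
F4 | step 6 | 2-[2,6-bis(methoxymethoxy)-4-tri(propan-2-yl)silyloxyphenyl]-N-methoxy-N-methyl-2-oxoacetamide | CON(C)C(=O)C(=O)c1c(OCOC)cc(O[Si](C(C)C)(C(C)C)C(C)C)cc1OCOC
F5 | step 6 | 1-[2,6-bis(methoxymethoxy)-4-tri(propan-2-yl)silyloxyphenyl]-2-[4-(3-methylbut-2-enyloxy)phenyl]ethane-1,2-dione | COCOc1cc(O[Si](C(C)C)(C(C)C)C(C)C)cc(OCOC)c1C(=O)C(=O)c1ccc(OCC=C(C)C)cc1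
F6 | step 6 | 1-[4-hydroxy-2,6-bis(methoxymethoxy)phenyl]-2-[4-(3-methylbut-2-enyloxy)phenyl]ethane-1,2-dione | COCOc1cc(O)cc(OCOC)c1C(=O)C(=O)c1ccc(OCC=C(C)C)cc1
F7 | step 6 | 1-[2,6-bis(methoxymethoxy)-4-(2-methylbut-3-yn-2-yloxy)phenyl]-2-[4-(3-methylbut-2-enyloxy)phenyl]ethane-1,2-dione | C#CC(C)(C)Oc1cc(OCOC)c(C(=O)C(=O)c2ccc(OCC=C(C)C)cc2)c(OCOC)c1
F8 | step 5 | N-methoxy-N-methyl-2-oxo-2-(2,4,6-trihydroxyphenyl)acetamide | CON(C)C(=O)C(=O)c1c(O)cc(O)cc1O
F9 | step 5 | 2-[2,6-dihydroxy-4-(2-methylbut-3-yn-2-yloxy)phenyl]-N-methoxy-N-methyl-2-oxoacetamide | CON(C)C(=O)C(=O)c1c(O)cc(OC(C)(C)C#C)cc1O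
F10 | step 5 | 2-[2-hydroxy-6-(methoxymethoxy)-4-(2-methylbut-3-yn-2-yloxy)phenyl]-N-methoxy-N-methyl-2-oxoacetamide | CON(C)C(=O)C(=O)c1c(O)cc(OC(C)(C)C#C)cc1OCOC
F11 | step 5 | 2-[5-hydroxy-7-(methoxymethoxy)-2,2-dimethyl-2H-chromen-6-yl]-N-methoxy-N-methyl-2-oxoacetamide | CON(C)C(=O)C(=O)c1c(OCOC)cc2OC(C)(C)C=Cc2c1O
F12 | step 5 | N-methoxy-2-[5-methoxy-7-(methoxymethoxy)-2,2-dimethyl-2H-chromen-6-yl]-N-methyl-2-oxoacetamide | CON(C)C(=O)C(=O)c1c(OCOC)cc2OC(C)(C)C=Cc2c1OC
F13 | step 4 | bromomagnesium 1,4-dimethyl-2-[4-(3-methylbut-2-enyloxy)phenyl]-3-oxopiperazin-2-olate (racemic, not isolated) | Br[Mg]OC1(c2ccc(OCC=C(C)C)cc2)N(C)CCN(C)C1=O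
F14 | step 4 | lithium bromomagnesium 1,4-dimethyl-2-[4-(3-methylbut-2-enyloxy)phenyl]-3-[2,4,6-tris(methoxymethoxy)phenyl]piperazine-2,3-diolate (mixture of stereoisomers, not isolated) | Br[Mg]OC1(c2ccc(OCC=C(C)C)cc2)N(C)CCN(C)C1(O[Li])c1c(OCOC)cc(OCOC)cc1OCOC
A1 | alternative 1 | 1-(7-hydroxy-5-methoxy-2,2-dimethyl-2H-chromen-6-yl)-2,2-dimethoxy-2-[4-(3-methylbut-2-enyloxy)phenyl]ethanone | COc1c2c(cc(O)c1C(=O)C(OC)(OC)c1ccc(OCC=C(C)C)cc1)OC(C)(C)C=C2
A2 | alternative 1 | 5-methoxy-2,2-dimethyl-6-(trimethylsilyl)-2H-chromen-7-yl trifluoromethanesulfonate | COc1c2C=CC(C)(C)Oc2cc(OS(=O)(=O)C(F)(F)F)c1[Si](C)(C)C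
A3 | alternative 1 | 6,7-didehydro-5-methoxy-2,2-dimethyl-2H-chromene (aryne) | COC1=C2C=CC(C)(C)OC2=CC#C1
A4 | alternative 1 | 2,2-dimethoxy-2-[4-(3-methylbut-2-enyloxy)phenyl]acetic acid | COC(OC)(C(=O)O)c1ccc(OCC=C(C)C)cc1
A5 | alternative 2 | 2-hydroxy-2-[5-methoxy-7-(methoxymethoxy)-2,2-dimethyl-2H-chromen-6-yl]-1-[4-(3-methylbut-2-enyloxy)phenyl]ethanone (racemic) | COc1c2c(cc(OCOC)c1C(O)C(=O)c1ccc(OCC=C(C)C)cc1)OC(C)(C)C=C2
A6 | alternative 2 | 5-methoxy-7-(methoxymethoxy)-2,2-dimethyl-2H-chromene-6-carbaldehyde | COc1c2C=CC(C)(C)Oc2cc(OCOC)c1C=O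
A7 | alternative 2 | 2-isocyano-2,4,4-trimethylpentane (1,1,3,3-tetramethylbutyl isocyanide) | CC(C)(C)CC(C)(C)[N+]#[C-]
A8 | alternative 2 | [4-(3-methylbut-2-enyloxy)phenyl]lithium | [Li]c1ccc(OCC=C(C)C)cc1
A9 | alternative 2 | [[4-(3-methylbut-2-enyloxy)phenyl](2,4,4-trimethylpentan-2-ylimino)methyl]lithium | [Li]C(=NC(C)(C)CC(C)(C)C)c1ccc(OCC=C(C)C)cc1
A10 | alternative 3 | 1-[5-methoxy-7-(methoxymethoxy)-2,2-dimethyl-2H-chromen-6-yl]-2-[4-(3-methylbut-2-enyloxy)phenyl]ethane-1,2-dione (identical with 19) | COCOc1cc2OC(C)(C)C=Cc2c(OC)c1C(=O)C(=O)c1ccc(OCC=C(C)C)cc1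
A11 | alternative 3 | 6-bromo-5-methoxy-7-(methoxymethoxy)-2,2-dimethyl-2H-chromene | COc1c2C=CC(C)(C)Oc2cc(OCOC)c1Br
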